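**Retrosynthetic overview**
1. Stenosporic acid 8 is a depside. The one strategic disconnection is the ester C(acyl)–O(aryl) bond between ring A (2-hydroxy-4-methoxy-6-propylbenzoyl) and the 4-OH of ring B (olivetolic acid).
2. That bond is made last, by an oxidative carbene-catalysed coupling of ring A aldehyde 4 with unprotected olivetolic acid 6, with no protecting groups.
3. Aldehyde 4 comes from divarinol 1 by Vilsmeier formylation and selective 4-O-methylation.
4. Acid 6 comes from olivetol 5 by ortho-carboxylation.
5. No ring is built: both benzene rings are bought as the resorcinols 1 and 5, and the route is convergent (2 + 1 + 1 steps).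

Assumption: stenosporic acid has no stereocentre, stereoaxis or stereogenic double bond, so the structure given is achiral and no stereocontrol is needed. The route has not been run; yields are not claimed.

**Route**

Step 1
Reactants: 1 divarinol (5-propylbenzene-1,3-diol)
Product: 3 2,4-dihydroxy-6-propylbenzaldehyde, via aryl iminium chloride 2 (not isolated)
Conditions: POCl3 (1.2 equiv), DMF, 0 °C to rt; then H2O, 50 °C
Reagents that add atoms: N,N-dimethylformamide CN(C)C=O (formyl carbon); water O (carbonyl oxygen)
Why: Vilsmeier–Haack formylation; the chloroiminium ion attacks the ring position that is para to one hydroxyl and ortho to the other, as is established for orcinol, and the iminium salt 2 is hydrolysed on aqueous work-up.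

Step 2
Reactants: 3 2,4-dihydroxy-6-propylbenzaldehyde
Product: 4 2-hydroxy-4-methoxy-6-propylbenzaldehyde
Conditions: MeI (1.05 equiv), K2CO3 (1.0 equiv), acetone, rt to 40 °C
Reagents that add atoms: iodomethane CI
Why: Williamson ether synthesis; the 4-OH is the more acidic one (para to the formyl group) and is free, whereas the 2-OH is held in an intramolecular hydrogen bond to the formyl oxygen, so one equivalent of MeI alkylates only O-4.

Step 3
Reactants: 5 olivetol (5-pentylbenzene-1,3-diol)
Product: 6 olivetolic acid (2,4-dihydroxy-6-pentylbenzoic acid)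
Conditions: MeOMgOCO2Me (2 M in DMF, 5 equiv), 125 °C, 3 h; then cold 2 M HCl
Reagents that add atoms: methyl magnesium carbonate (methoxymagnesium methyl carbonate) CO[Mg]OC(=O)OC
Why: Kolbe–Schmitt-type ortho-carboxylation with Stiles' reagent; the magnesium chelate of the salicylate product pulls the reversible carboxylation forward and places CO2H ortho to one hydroxyl and para to the other.

Step 4
Reactants: 4 2-hydroxy-4-methoxy-6-propylbenzaldehyde; 6 olivetolic acid
Product: 8 stenosporic acid (2-hydroxy-4-[(2-hydroxy-4-methoxy-6-propylbenzoyl)oxy]-6-pentylbenzoic acid), via acyl triazolium iodide 7 (not isolated)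
Conditions: 1,4-dimethyl-4H-1,2,4-triazol-1-ium iodide (10 mol%), DBU (2.2 equiv), 3,3',5,5'-tetra-tert-butyl-4,4'-diphenoquinone (1.2 equiv), THF, 4 Å MS, 25 °C, 4 (1.2 equiv) added over 3 h to 6 (1.0 equiv); then cold 1 M HCl
Reagents that add atoms: none
Why: Proposed new method: a protecting-group-free oxidative depside coupling in which the small N-methyl triazolylidene (freed by DBU) adds to the hindered but hydrogen-bond-activated formyl group of 4, the Breslow intermediate is oxidised by the diphenoquinone (two electrons) to acyl triazolium 7, and 7 acylates the 4-phenoxide of the olivetolate dianion, either by direct addition–elimination or after loss of the carbene from its ortho-phenoxide as a sterically undemanding quinoketene; that phenoxide is the only unhindered, non-chelated oxygen nucleophile present, because the 2-OH groups of both partners are locked in hydrogen bonds and the carboxylate can only give a reversible mixed anhydride; the closest known reaction type is the N-heterocyclic-carbene-catalysed oxidative esterification of aldehydes with alcohols and simple phenols, which has not been shown for a 2,6-disubstituted salicylaldehyde donor or for an unprotected dihydroxybenzoic acid acceptor.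

**Compound list**
1 | divarinol (5-propylbenzene-1,3-diol) | CCCc1cc(O)cc(O)c1 | starting material
2 | N-[(2,4-dihydroxy-6-propylphenyl)methylidene]-N-methylmethanaminium chloride (aryl iminium chloride) | CCCc1cc(O)cc(O)c1C=[N+](C)C.[Cl-] | intermediate
3 | 2,4-dihydroxy-6-propylbenzaldehyde | CCCc1cc(O)cc(O)c1C=O | intermediate
4 | 2-hydroxy-4-methoxy-6-propylbenzaldehyde | CCCc1cc(OC)cc(O)c1C=O | intermediate
5 | olivetol (5-pentylbenzene-1,3-diol) | CCCCCc1cc(O)cc(O)c1 | starting material
6 | olivetolic acid (2,4-dihydroxy-6-pentylbenzoic acid) | CCCCCc1cc(O)cc(O)c1C(=O)O | intermediate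
7 | 5-(2-hydroxy-4-methoxy-6-propylbenzoyl)-1,4-dimethyl-4H-1,2,4-triazol-1-ium iodide (acyl triazolium iodide) | CCCc1cc(OC)cc(O)c1C(=O)C1=[N+](C)N=CN1C.[I-] | intermediate
8 | stenosporic acid (2-hydroxy-4-[(2-hydroxy-4-methoxy-6-propylbenzoyl)oxy]-6-pentylbenzoic acid; achiral) | CCCCCc1cc(OC(=O)c2c(O)cc(OC)cc2CCC)cc(O)c1C(=O)O | target

**Step count**
Total steps: 4. Longest linear sequence: 3 (1 → 3 → 4 → 8); step 3 (5 → 6) is the second branch.

**Three steps most likely to fail**

Step 4 (the proposed new coupling). The risks are slow carbene addition to the di-ortho-substituted, electron-rich aldehyde, deactivation of 4 as its phenoxide, self-condensation of 6 through the mixed anhydride, and hydrolysis of 7 by traces of water. The fallback is the classical protected depside synthesis; it sets out from 4 and 6 and comes back at 8. Aldehyde 4 is O-benzylated (BnBr, K2CO3, DMF, 60 °C) to 2-(benzyloxy)-4-methoxy-6-propylbenzaldehyde F1. Lindgren–Pinnick oxidation (NaClO2, NaH2PO4, 2-methylbut-2-ene, t-BuOH/H2O) then gives 2-(benzyloxy)-4-methoxy-6-propylbenzoic acid F2. Acid 6 is converted through its carboxylate (BnBr, KHCO3, DMF, rt) into benzyl 2,4-dihydroxy-6-pentylbenzoate F3. F2 is activated with trifluoroacetic anhydride in toluene at rt as 2-(benzyloxy)-4-methoxy-6-propylbenzoic trifluoroacetic anhydride F4, which acylates the free, non-chelated 4-OH of F3 to give benzyl 4-{[2-(benzyloxy)-4-methoxy-6-propylbenzoyl]oxy}-2-hydroxy-6-pentylbenzoate F5. Hydrogenolysis (H2, 1 atm, 10% Pd/C, EtOAc, rt) removes both benzyl groups and delivers 8.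

Step 3 (carboxylation of olivetol). The risks are the regioisomeric 2,6-dihydroxy-4-pentylbenzoic acid, incomplete conversion, and decarboxylation of 6 during acidification. The fallback replaces direct carboxylation by formylation and oxidation; it sets out from 5 and comes back at 6. Vilsmeier–Haack formylation of 5 (POCl3, DMF, 0 °C to rt) gives N-[(2,4-dihydroxy-6-pentylphenyl)methylidene]-N-methylmethanaminium chloride F6, which is hydrolysed with water to 2,4-dihydroxy-6-pentylbenzaldehyde F7. Lindgren–Pinnick oxidation of F7 (NaClO2, NaH2PO4, DMSO/H2O, rt, with DMSO as hypochlorite scavenger so the resorcinol ring is not chlorinated) gives 6.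

Step 2 (mono-methylation). The risks are over-methylation to the dimethyl ether and incomplete conversion, which give mixtures that are tedious to separate. The fallback replaces selective alkylation by exhaustive methylation and chelation-controlled demethylation; it sets out from 3 and comes back at 4. Compound 3 is fully methylated (MeI, 3 equiv, K2CO3, DMF, 60 °C) to 2,4-dimethoxy-6-propylbenzaldehyde F8. BCl3 (CH2Cl2, −78 to 0 °C) then cleaves only the methoxy group ortho to the formyl group, through the boron chelate, to give 4.

**Further compounds**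
F1 | step 4 | 2-(benzyloxy)-4-methoxy-6-propylbenzaldehyde | CCCc1cc(OC)cc(OCc2ccccc2)c1C=O
F2 | step 4 | 2-(benzyloxy)-4-methoxy-6-propylbenzoic acid | CCCc1cc(OC)cc(OCc2ccccc2)c1C(=O)O
F3 | step 4 | benzyl 2,4-dihydroxy-6-pentylbenzoate | CCCCCc1cc(O)cc(O)c1C(=O)OCc1ccccc1
F4 | step 4 | 2-(benzyloxy)-4-methoxy-6-propylbenzoic trifluoroacetic anhydride | CCCc1cc(OC)cc(OCc2ccccc2)c1C(=O)OC(=O)C(F)(F)F
F5 | step 4 | benzyl 4-{[2-(benzyloxy)-4-methoxy-6-propylbenzoyl]oxy}-2-hydroxy-6-pentylbenzoate | CCCCCc1cc(OC(=O)c2c(OCc3ccccc3)cc(OC)cc2CCC)cc(O)c1C(=O)OCc1ccccc1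
F6 | step 3 | N-[(2,4-dihydroxy-6-pentylphenyl)methylidene]-N-methylmethanaminium chloride | CCCCCc1cc(O)cc(O)c1C=[N+](C)C.[Cl-]
F7 | step 3 | 2,4-dihydroxy-6-pentylbenzaldehyde | CCCCCc1cc(O)cc(O)c1C=O
F8 | step 2 | 2,4-dimethoxy-6-propylbenzaldehyde | CCCc1cc(OC)cc(OC)c1C=O
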